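**Retrosynthetic overview**
1. Praesorether F (21) comes from its pentakis(methoxymethyl) ether 20 by one acidic global deprotection.
2. The diaryl ether C–O bond is cut by SNAr: ring B phenoxide plus ring C aryl fluoride 18, whose fluorine sits between CHO and CO2Me.
3. The diarylmethane C–C bond is cut into a ring B aryllithium (ortho-lithiation between two OMOM groups) plus ring A aldehyde 4, followed by ionic deoxygenation of the carbinol.
4. Ring A comes from methyl orsellinate (formylation), ring B from orcylaldehyde (Baeyer–Villiger), ring C from 3-fluoro-5-methylphenol (bromination, ortho-lithiation/formylation, carbonylation).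
5. No ring is built: all three benzene rings are bought. They are joined A + B first, then C.

Assumption: the target SMILES contains no stereocentre, so the compound is achiral and is made as such; compounds 1, 5 and 13 are taken as commercial.

**Step 1**
Reactants: 1 methyl orsellinate (methyl 2,4-dihydroxy-6-methylbenzoate)
Product: 3 methyl haematommate (methyl 3-formyl-2,4-dihydroxy-6-methylbenzoate), via alpha-chloro ether 2 (not isolated)
Conditions: Cl2CHOMe, TiCl4, CH2Cl2, 0 °C to rt; then aq. HCl
Reagents that add atoms: dichloromethyl methyl ether COC(Cl)Cl; water O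
Why: Rieche formylation of the titanium phenoxide goes mainly to C3, the carbon flanked by both hydroxyls and favoured by bond fixation of the ester chelate, and the minor 5-formyl isomer is removed by crystallisation; no stereocentre.

**Step 2**
Reactants: 3 methyl haematommate
Product: 4 methyl 3-formyl-2,4-bis(methoxymethoxy)-6-methylbenzoate
Conditions: NaH, MOMCl, DMF, 0 °C to rt
Reagents that add atoms: chloromethyl methyl ether COCCl
Why: Williamson-type O-alkylation of both sodium phenoxides masks the acidic hydroxyls before the organolithium step; the aldehyde has no alpha-hydrogen and is untouched.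

**Step 3**
Reactants: 5 2,4-dihydroxy-6-methylbenzaldehyde (orcylaldehyde)
Product: 6 2,4-bis(methoxymethoxy)-6-methylbenzaldehyde
Conditions: NaH, MOMCl, DMF, 0 °C to rt
Reagents that add atoms: chloromethyl methyl ether COCCl
Why: O-alkylation of both phenoxides installs the two MOM groups that later direct the lithiation.

**Step 4**
Reactants: 6 2,4-bis(methoxymethoxy)-6-methylbenzaldehyde
Product: 8 2,4-bis(methoxymethoxy)-6-methylphenol, via aryl formate 7 (not isolated)
Conditions: mCPBA, CH2Cl2, 0 °C to rt; aq. NaHCO3 wash; then K2CO3 (cat.), MeOH, rt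
Reagents that add atoms: 3-chloroperoxybenzoic acid O=C(OO)c1cccc(Cl)c1
Why: Baeyer–Villiger (Dakin-type) oxidation, in which the electron-rich aryl group migrates in preference to hydrogen, gives the formate, and methanolysis frees the phenol.

**Step 5**
Reactants: 8 2,4-bis(methoxymethoxy)-6-methylphenol
Product: 9 tert-butyl[2,4-bis(methoxymethoxy)-6-methylphenoxy]dimethylsilane
Conditions: TBSCl, imidazole, DMF, rt
Reagents that add atoms: tert-butyldimethylsilyl chloride CC(C)(C)[Si](C)(C)Cl
Why: Silylation gives a base-stable phenol mask that is orthogonal to MOM and is later removed by fluoride in the ether-forming step.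

**Step 6**
Reactants: 9 tert-butyl[2,4-bis(methoxymethoxy)-6-methylphenoxy]dimethylsilane; 4 methyl 3-formyl-2,4-bis(methoxymethoxy)-6-methylbenzoate
Product: 11 methyl 3-[{3-[(tert-butyldimethylsilyl)oxy]-2,6-bis(methoxymethoxy)-4-methylphenyl}(hydroxy)methyl]-2,4-bis(methoxymethoxy)-6-methylbenzoate (racemic), via aryllithium 10 (not isolated)
Conditions: n-BuLi (1.05 equiv to 9), THF, -20 to 0 °C; then 4, -78 to -20 °C; then H2O
Reagents that add atoms: none
Why: Directed ortho-metalation at the only C–H flanked by two OMOM groups, then 1,2-addition to the aldehyde, which is far more reactive than the doubly ortho-substituted ester; the new carbinol stereocentre is racemic and is erased in step 7.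

**Step 7**
Reactants: 11 the diaryl carbinol
Product: 12 methyl 3-{3-[(tert-butyldimethylsilyl)oxy]-2,6-bis(methoxymethoxy)-4-methylbenzyl}-2,4-bis(methoxymethoxy)-6-methylbenzoate
Conditions: Et3SiH (5 equiv), TFA (3 equiv), CH2Cl2, -40 to 0 °C
Reagents that add atoms: none
Why: Ionic hydrogenation: the carbinol, flanked by four ortho-alkoxy groups, ionises with dilute acid at low temperature and the cation is trapped by silane hydride before MOM or silyl ethers are cleaved; the stereocentre is removed.

**Step 8**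
Reactants: 13 3-fluoro-5-methylphenol
Product: 14 4-bromo-3-fluoro-5-methylphenol
Conditions: NBS, MeCN, -20 °C to rt
Reagents that add atoms: N-bromosuccinimide O=C1CCC(=O)N1Br
Why: Electrophilic aromatic bromination goes para to the free hydroxyl, as it does with 3,5-dimethylphenol.

**Step 9**
Reactants: 14 4-bromo-3-fluoro-5-methylphenol
Product: 15 2-bromo-1-fluoro-5-(methoxymethoxy)-3-methylbenzene
Conditions: NaH, MOMCl, THF/DMF, 0 °C
Reagents that add atoms: chloromethyl methyl ether COCCl
Why: O-alkylation of the phenoxide installs a MOM group that both protects the oxygen and directs the next metalation.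

**Step 10**
Reactants: 15 2-bromo-1-fluoro-5-(methoxymethoxy)-3-methylbenzene
Product: 17 3-bromo-2-fluoro-6-(methoxymethoxy)-4-methylbenzaldehyde, via aryllithium 16 (not isolated)
Conditions: LiN(i-Pr)2, THF, -78 °C; then DMF, -78 °C; then H2O
Reagents that add atoms: N,N-dimethylformamide CN(C)C=O
Why: Directed ortho-metalation with a lithium amide (no bromine–lithium exchange) removes the most acidic proton, the one between F and OMOM, and formylation with DMF follows; at -78 °C the ortho-fluoro aryllithium does not lose LiF.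

**Step 11**
Reactants: 17 3-bromo-2-fluoro-6-(methoxymethoxy)-4-methylbenzaldehyde
Product: 18 methyl 2-fluoro-3-formyl-4-(methoxymethoxy)-6-methylbenzoate
Conditions: Pd(OAc)2 (5 mol%), Xantphos (10 mol%), CO (1 atm), MeOH (5 equiv), Et3N, toluene, 80 °C
Reagents that add atoms: carbon monoxide [C-]#[O+]; methanol CO
Why: Palladium-catalysed methoxycarbonylation: zerovalent palladium inserts into the C–Br bond, CO insertion and methanolysis give the ester, and the ester is installed only now so that no base ever meets an ortho-toluate.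

**Step 12**
Reactants: 12 the silyl-protected diarylmethane; 18 methyl 2-fluoro-3-formyl-4-(methoxymethoxy)-6-methylbenzoate
Product: 20 methyl 2-{3-[3-(methoxycarbonyl)-2,6-bis(methoxymethoxy)-4-methylbenzyl]-2,4-bis(methoxymethoxy)-6-methylphenoxy}-3-formyl-4-(methoxymethoxy)-6-methylbenzoate, via cesium phenoxide 19 (not isolated)
Conditions: CsF, DMF, rt to 60 °C
Reagents that add atoms: none
Why: Fluoride cleaves the aryl silyl ether to the cesium phenoxide, which displaces the fluoride lying ortho to both CHO and CO2Me by addition–elimination (SNAr), and the fluoride released keeps the desilylation going.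

**Step 13**
Reactants: 20 the pentakis(methoxymethyl) ether
Product: 21 Praesorether F
Conditions: HCl (cat.), MeOH, 40 °C, dilute; then H2O
Reagents that add atoms: none
Why: Acid-catalysed acetal exchange removes all five MOM groups as dimethoxymethane; methyl esters cannot transesterify in methanol, and any dimethyl acetal of the aldehyde reverts on aqueous work-up; no stereocentre is present.

**Compound list**
1 | methyl orsellinate (methyl 2,4-dihydroxy-6-methylbenzoate) | COC(=O)c1c(C)cc(O)cc1O | starting material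
2 | methyl 3-[chloro(methoxy)methyl]-2,4-dihydroxy-6-methylbenzoate (titanium-bound) | COC(=O)c1c(C)cc(O)c(C(Cl)OC)c1O | intermediate
3 | methyl haematommate (methyl 3-formyl-2,4-dihydroxy-6-methylbenzoate) | COC(=O)c1c(C)cc(O)c(C=O)c1O | intermediate
4 | methyl 3-formyl-2,4-bis(methoxymethoxy)-6-methylbenzoate | COC(=O)c1c(C)cc(OCOC)c(C=O)c1OCOC | intermediate
5 | 2,4-dihydroxy-6-methylbenzaldehyde (orcylaldehyde) | O=Cc1c(C)cc(O)cc1O | starting material
6 | 2,4-bis(methoxymethoxy)-6-methylbenzaldehyde | O=Cc1c(C)cc(OCOC)cc1OCOC | intermediate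
7 | 2,4-bis(methoxymethoxy)-6-methylphenyl formate | O=COc1c(C)cc(OCOC)cc1OCOC | intermediate
8 | 2,4-bis(methoxymethoxy)-6-methylphenol | Oc1c(C)cc(OCOC)cc1OCOC | intermediate
9 | tert-butyl[2,4-bis(methoxymethoxy)-6-methylphenoxy]dimethylsilane | CC(C)(C)[Si](C)(C)Oc1c(C)cc(OCOC)cc1OCOC | intermediate
10 | {3-[(tert-butyldimethylsilyl)oxy]-2,6-bis(methoxymethoxy)-4-methylphenyl}lithium | [Li]c1c(OCOC)cc(C)c(O[Si](C)(C)C(C)(C)C)c1OCOC | intermediate
11 | methyl 3-[{3-[(tert-butyldimethylsilyl)oxy]-2,6-bis(methoxymethoxy)-4-methylphenyl}(hydroxy)methyl]-2,4-bis(methoxymethoxy)-6-methylbenzoate (racemic) | COC(=O)c1c(C)cc(OCOC)c(C(O)c2c(OCOC)cc(C)c(O[Si](C)(C)C(C)(C)C)c2OCOC)c1OCOC | intermediate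
12 | methyl 3-{3-[(tert-butyldimethylsilyl)oxy]-2,6-bis(methoxymethoxy)-4-methylbenzyl}-2,4-bis(methoxymethoxy)-6-methylbenzoate | COC(=O)c1c(C)cc(OCOC)c(Cc2c(OCOC)cc(C)c(O[Si](C)(C)C(C)(C)C)c2OCOC)c1OCOC | intermediate
13 | 3-fluoro-5-methylphenol | Cc1cc(O)cc(F)c1 | starting material
14 | 4-bromo-3-fluoro-5-methylphenol | Cc1cc(O)cc(F)c1Br | intermediate
15 | 2-bromo-1-fluoro-5-(methoxymethoxy)-3-methylbenzene | Cc1cc(OCOC)cc(F)c1Br | intermediate
16 | [3-bromo-2-fluoro-6-(methoxymethoxy)-4-methylphenyl]lithium | Cc1cc(OCOC)c([Li])c(F)c1Br | intermediate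
17 | 3-bromo-2-fluoro-6-(methoxymethoxy)-4-methylbenzaldehyde | Cc1cc(OCOC)c(C=O)c(F)c1Br | intermediate
18 | methyl 2-fluoro-3-formyl-4-(methoxymethoxy)-6-methylbenzoate | COC(=O)c1c(C)cc(OCOC)c(C=O)c1F | intermediate
19 | cesium 3-[3-(methoxycarbonyl)-2,6-bis(methoxymethoxy)-4-methylbenzyl]-2,4-bis(methoxymethoxy)-6-methylphenolate | COC(=O)c1c(C)cc(OCOC)c(Cc2c(OCOC)cc(C)c([O-])c2OCOC)c1OCOC.[Cs+] | intermediate
20 | methyl 2-{3-[3-(methoxycarbonyl)-2,6-bis(methoxymethoxy)-4-methylbenzyl]-2,4-bis(methoxymethoxy)-6-methylphenoxy}-3-formyl-4-(methoxymethoxy)-6-methylbenzoate | COC(=O)c1c(C)cc(OCOC)c(Cc2c(OCOC)cc(C)c(Oc3c(C=O)c(OCOC)cc(C)c3C(=O)OC)c2OCOC)c1OCOC | intermediate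
21 | Praesorether F (methyl 2-{3-[2,6-dihydroxy-3-(methoxycarbonyl)-4-methylbenzyl]-2,4-dihydroxy-6-methylphenoxy}-3-formyl-4-hydroxy-6-methylbenzoate) | COC(=O)c1c(C)cc(O)c(Cc2c(O)cc(C)c(Oc3c(C=O)c(O)cc(C)c3C(=O)OC)c2O)c1O | target

**Totals**
Total step count: 13.
Longest linear sequence: 7 steps (5 → 6 → 8 → 9 → 11 → 12 → 20 → 21; steps 3, 4, 5, 6, 7, 12, 13).

**Three steps most likely to fail**

Step 1 (regiochemistry of the formylation, C3 against C5). The fallback sets out from 1 and comes back at 3, with the carbon delivered by a chelate-controlled sigmatropic shift instead of an electrophilic substitution. Allyl bromide and K2CO3 in acetone alkylate only the non-chelated 4-hydroxyl to give methyl 4-(allyloxy)-2-hydroxy-6-methylbenzoate F1. Heating in N,N-diethylaniline at 190 °C (aromatic Claisen rearrangement, directed to C3 by bond fixation of the ester chelate) gives methyl 3-allyl-2,4-dihydroxy-6-methylbenzoate F2. RuHCl(CO)(PPh3)3 (cat.) in toluene at 80 °C moves the double bond into conjugation to give methyl 2,4-dihydroxy-6-methyl-3-[(E)-prop-1-en-1-yl]benzoate F3. Ozonolysis (O3, CH2Cl2/MeOH, -78 °C; Me2S) then gives 3.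

Step 7 (ionic hydrogenation may strip MOM or silyl groups, or the very stabilised cation may resist hydride). The fallback sets out from 11 and comes back at 12 without any acid. Ac2O, DMAP and Et3N in CH2Cl2 give the benzylic acetate methyl 3-[acetoxy{3-[(tert-butyldimethylsilyl)oxy]-2,6-bis(methoxymethoxy)-4-methylphenyl}methyl]-2,4-bis(methoxymethoxy)-6-methylbenzoate F4. Hydrogenolysis (H2, Pd/C, EtOAc, Et3N, rt) then gives 12; no benzyl group or aldehyde is present at this stage.

Step 12 (SNAr to a diaryl ether with four ortho substituents). The fallback sets out from 12 and 3 and comes back at 20, with metal-catalysed C–O coupling in place of addition–elimination. Bu4NF in THF at 0 °C frees the phenol methyl 3-[3-hydroxy-2,6-bis(methoxymethoxy)-4-methylbenzyl]-2,4-bis(methoxymethoxy)-6-methylbenzoate F5 from 12. From 3, MOMCl and i-Pr2NEt at 0 °C protect only the more accessible 4-hydroxyl to give methyl 3-formyl-2-hydroxy-4-(methoxymethoxy)-6-methylbenzoate F6. Tf2O and pyridine convert F6 into the aryl triflate methyl 3-formyl-4-(methoxymethoxy)-6-methyl-2-{[(trifluoromethyl)sulfonyl]oxy}benzoate F7. Coupling of F5 with F7 (Pd(OAc)2, t-BuBrettPhos, K3PO4, toluene, 100 °C) gives 20.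

**Further compounds**
F1 | step 1 | methyl 4-(allyloxy)-2-hydroxy-6-methylbenzoate | COC(=O)c1c(C)cc(OCC=C)cc1O
F2 | step 1 | methyl 3-allyl-2,4-dihydroxy-6-methylbenzoate | COC(=O)c1c(C)cc(O)c(CC=C)c1O
F3 | step 1 | methyl 2,4-dihydroxy-6-methyl-3-[(E)-prop-1-en-1-yl]benzoate | COC(=O)c1c(C)cc(O)c(/C=C/C)c1O
F4 | step 7 | methyl 3-[acetoxy{3-[(tert-butyldimethylsilyl)oxy]-2,6-bis(methoxymethoxy)-4-methylphenyl}methyl]-2,4-bis(methoxymethoxy)-6-methylbenzoate | COC(=O)c1c(C)cc(OCOC)c(C(OC(C)=O)c2c(OCOC)cc(C)c(O[Si](C)(C)C(C)(C)C)c2OCOC)c1OCOC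
F5 | step 12 | methyl 3-[3-hydroxy-2,6-bis(methoxymethoxy)-4-methylbenzyl]-2,4-bis(methoxymethoxy)-6-methylbenzoate | COC(=O)c1c(C)cc(OCOC)c(Cc2c(OCOC)cc(C)c(O)c2OCOC)c1OCOC
F6 | step 12 | methyl 3-formyl-2-hydroxy-4-(methoxymethoxy)-6-methylbenzoate | COC(=O)c1c(C)cc(OCOC)c(C=O)c1O
F7 | step 12 | methyl 3-formyl-4-(methoxymethoxy)-6-methyl-2-{[(trifluoromethyl)sulfonyl]oxy}benzoate | COC(=O)c1c(C)cc(OCOC)c(C=O)c1OS(=O)(=O)C(F)(F)F
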